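Read at 20 min, a flask holds the target that has formed less what has since aged away, so reckon the age of that target first.

    substrate + target → 2 target (k1 = 13.4 M⁻¹ min⁻¹)
    substrate → target (k2 = 0.00322 min⁻¹)
    target → over-reaction product (k3 = 0.0144 min⁻¹)

common to all: target 5.50 mM
- midnight: substrate 0.11 M; a single well-mixed tank run continuously and read at steady state, 20 min in it on average
- dawn: substrate 0.11 M; everything together in a closed stirred flask, run for 20 min; time 20 min
- dusk: substrate 0.11 M; plug flow through a tube for 20 min, no back-mixing; time 20 min
- autumn: substrate 0.11 M (fed, over 16.0 min); a stirred flask in which substrate is dosed at a steady rate over 16.0 min without added volume, worked up at 20 min; time 20 min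

- the stated concentrations are those of everything mixed, before any reaction; amounts are the same in each set-up
- the feed brings no volume worth counting
- run time (dawn): 20 min

- the set-up with the highest amount of target at the outlet or at the end, in percent of the substrate put in ("none" if the first two lie within 2 percentage points) (midnight / dawn / dusk / autumn / none)
- amount of target at the outlet or at the end, in percent of the substrate put in, midnight
- amount of target at the outlet or at the end, in percent of the substrate put in, dawn
- amount of target at the outlet or at the end, in percent of the substrate put in, dusk
- amount of target at the outlet or at the end, in percent of the substrate put in, autumn

1. Start with the fastest clock, in dawn and dusk, which run alike since neither mixes early with late material. While substrate lasts, target multiplies itself with a rate constant of 1.55 min⁻¹, the first constant times the sum of both charges.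

2. Find the birth time (the induction time of this self-feeding rise), the moment when c(substrate) and c(target) stand equal: ln of the charge ratio divided by that rate constant, 1.94 min.

3. Treat the target in dawn and dusk as born at that moment, because its half-life of 48 min is far longer than the birth time. Leave out the uncatalysed step, because at the start of dusk the self-feeding step uses substrate 23 times as fast as the uncatalysed step does, and both steps make target.

4. Take the pool, substrate plus seed, as 105% of the substrate, and shrink it exponentially by the third constant times the age. Dawn and dusk come to 81.0%.

5. In autumn, take the average birth at half the dosing time, an age of 12.0 min, which gives 88.3%. Hold this as a low figure, because at the charged target level substrate has a half-life of 9.4 min, not short against the 16.0 min feed, so births trail the dosing.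

6. In midnight, divide the pool by one plus the third constant times the stay: 89.7 mM of target. That leaves 4.39 mM of substrate, so the tank gives 78.4%. Commit to autumn.

7. The forecast gives 78.3%, 80.9%, 80.9% and 90.5%, the last above my figure, with best autumn: “Dosing keeps the target inventory low for the early part of the run”.

8. The simulation gives midnight 78.3%, dawn 81.0%, dusk 81.0% and autumn 90.6%, so best is autumn. Autumn stands 2.3 percentage points above my figure.

Now read dusk at 80 min instead. The age becomes 78.1 min, and the same rule gives 34.1%. The tube holds 34.1% target at that reading, and over-reaction product now holds most, at 70.9%.

(Its constants were set for the occasion.)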